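Its constants are assumed; no experiment stands behind them.

At the outset the charges of these flasks differ in nothing but their capture agent, and two chemists disagree about what that charge does to the yield at the end.

    starting material + enzyme ⇌ starting complex (K1 = 14 /M, k1 = 18000 /M/h)
    second substrate + starting complex ⇌ ternary complex (K2 = 1500 /M, k2 = 86000 /M/h)
    ternary complex → enzyme + product (k3 = 53 /h)
    second substrate → decomposed reagent (k4 = 0.048 /h)
    starting material + protic impurity → quenched substrate (k5 = 59 /M/h)
    capture agent + starting complex → trapped intermediate (k6 = 1300 /M/h)

| setting | violet | grey | teal | blue |
|---|---|---|---|---|
| starting material | 0.020 M | 0.020 M | 0.020 M | 0.020 M |
| second substrate | 0.0260 M | 0.0260 M | 0.0260 M | 0.0260 M |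
| protic impurity | 1.00 mM | 1.00 mM | 1.00 mM | 1.00 mM |
| capture agent | 0.800 mM | 1.20 mM | 2.00 mM | 3.00 mM |
| enzyme | 20 µM | 20 µM | 20 µM | 20 µM |
| time | 15 h | 15 h | 15 h | 15 h |

1. amount of product at the end, in percent of the starting material charged for violet, grey, teal, blue, in this order
2. how the row runs (rises all the way / rises, then falls / hardly changes / falls, then rises / falls all the way)

- "hardly changes" means that all values lie within two and a half points (for a concentration: within two and a half percent of the largest)
- run time (violet): 15 h

The first chemist holds the clock view and expects a flat row. In violet, capture agent attacks a starting complex at a pseudo-first-order rate of 1.04 /h, while second substrate carries the same complex onward at 2240 /h, which is far faster. A single visit therefore almost never ends in the trap. Second substrate, meanwhile, decays with a half-life of 14.4 h by its own step, whatever the capture agent charge, and this clock is close to the run time of 15 h. So, the first chemist argues, the row hardly changes.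

The second chemist, whose reckoning I adopt as my own, counts per lost enzyme instead of per visit, and divides the rate of product by the rate of trapping so that time drops out. Product is made from ternary complex and the trap takes starting complex, so their ratio is needed. Ternary complex is formed at the onward rate above and leaves by two exits, falling back at 57.3 /h and going on to product at 53 /h. While it is made as fast as it is used, it stands at 20.3 times the starting complex. Multiplying by the product constant and dividing by the trapping rate gives 1030 for violet at the full charge of second substrate. Call this the turnover budget: the molecules of product made for each enzyme lost to the trap. It falls in inverse proportion to capture agent, so blue has 275.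

Multiplied by the enzyme charge, the budget gives a ceiling. For violet that is 103% of the starting material, above the charge itself, so it sets no limit there at the outset. For blue it is 27.5%, well below the charge. These are ceilings, not yields, and since the budget shrinks as second substrate falls, I expect a falling row that ends under the blue ceiling.

The forecast, which stands on the second chemist's side with yields of its own below my ceilings, gives 34.5%, 30%, 24.5% and 20%, a row that falls all the way, on the ground that “more capture agent kills the catalyst sooner”.

The simulation gives 34.1%, 30.2%, 24.2% and 19.1%, so the row falls all the way.

Taking the trap step away lifts blue from 19.1% to 43.9%, the largest single effect. It also turns the change from violet to blue from −15 percentage points into 0 points, and that trap-free comparison is where the first chemist's flat row holds. In the flasks as run, violet shows 621 molecules of product per trapped enzyme against its budget of 1030, and blue shows 202 against 275, with second substrate down to 31.4% and 39.8% of its charge.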